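Ring A is a 2-carboxyresorcinol diether: C1 (CO2H) sits between the C2 and C6 oxygens, C4 and C5 are CH, and C3 carries a carbinol with the carbon skeleton of (S)-leucic acid. This pattern is what a Danheiser benzannulation delivers, so ring A is built de novo. In one operation an alkenyl diazoketone from L-leucic acid (7) and an aryl alkynyl ether that already holds ring B (18) form C1–C2, C2–C3, C4–C5 and C5–C6, giving the C2 phenol with the diaryl ether in place and the stereocentre untouched. The two silyl ethers differ (SiEt3 on the primary, t-BuMe2Si on the secondary oxygen) so that only the C1 arm is oxidised later.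

Key step: step 12

Remark: ring A is numbered from the carboxyl-bearing carbon (C1) to the aryloxy carbon (C6), ring B from its ether carbon. The (S) carbinol of the target has the same spatial arrangement as L-leucic acid, because the former carboxyl carbon becomes ring A C3. The transient ring stereocentres of 20 and 22 form as mixtures and vanish on aromatisation.

Step 1
Reactants: 1 (S)-2-hydroxy-4-methylpentanoic acid (L-leucic acid)
Product: 2 methyl (S)-2-hydroxy-4-methylpentanoate
Conditions: MeOH, H2SO4 (cat.), reflux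
Reagents that add atoms: methanol, CO
Why: Fischer esterification acts only at the carboxyl group, so the C–O stereocentre should keep its (S) configuration.

Step 2
Reactants: 2 methyl (S)-2-hydroxy-4-methylpentanoate
Product: 3 methyl (S)-2-[(tert-butyldimethylsilyl)oxy]-4-methylpentanoate
Conditions: t-BuMe2SiCl, imidazole, DMF, 25 °C
Reagents that add atoms: tert-butyldimethylsilyl chloride, CC(C)(C)[Si](C)(C)Cl
Why: Imidazole-promoted O-silylation (Corey conditions) of a secondary alcohol forms only an O–Si bond and should leave the stereocentre unchanged.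

Step 3
Reactants: 3 methyl (S)-2-[(tert-butyldimethylsilyl)oxy]-4-methylpentanoate
Product: 4 (S)-2-[(tert-butyldimethylsilyl)oxy]-4-methylpentanal
Conditions: i-Bu2AlH (1.1 equiv), CH2Cl2, −78 °C; MeOH, aq. KNaC4H4O6 (potassium sodium tartrate)
Reagents that add atoms: none
Why: Partial ester reduction with i-Bu2AlH should stop at the aldehyde because the aluminium hemiacetal of an α-silyloxy ester is stable at −78 °C, and the aldehyde is used crude so that the α-centre is not exposed to silica or base.

Step 4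
Reactants: 4 (S)-2-[(tert-butyldimethylsilyl)oxy]-4-methylpentanal
Product: 5 (S,E)-5-[(tert-butyldimethylsilyl)oxy]-7-methyloct-3-en-2-one
Conditions: Ph3P=CHC(O)CH3, CH2Cl2, 40 °C
Reagents that add atoms: 1-(triphenylphosphoranylidene)propan-2-one, CC(=O)C=P(c1ccccc1)(c1ccccc1)c1ccccc1
Why: Wittig olefination with a ketone-stabilised ylide should give the (E)-enone and is too weakly basic to epimerise the α-silyloxy aldehyde.

Step 5
Reactants: 5 (S,E)-5-[(tert-butyldimethylsilyl)oxy]-7-methyloct-3-en-2-one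
Product: 7 (S,E)-5-[(tert-butyldimethylsilyl)oxy]-1-diazo-7-methyloct-3-en-2-one, via trifluoroacetyl diketone 6 (not isolated)
Conditions: LiN(SiMe3)2, THF, −78 °C; CF3CO2CH2CF3, −78 °C; aq. HCl wash, crude 6 taken on; MeSO2N3, Et3N, H2O (1 equiv), MeCN, 25 °C
Reagents that add atoms: methanesulfonyl azide, CS(=O)(=O)N=[N+]=[N-]; 2,2,2-trifluoroethyl trifluoroacetate, O=C(OCC(F)(F)F)C(F)(F)F (its acyl group is held only in 6)
Why: Danheiser detrifluoroacetylative diazo transfer, in which kinetic deprotonation at the methyl group (not at the γ-CH), Claisen trifluoroacetylation and Regitz diazo transfer with loss of trifluoroacetate should give the diazomethyl enone without touching the alkene or the stereocentre.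

Step 6
Reactants: 8 2-methoxy-4-methylphenol (creosol)
Product: 9 2-hydroxy-3-methoxy-5-methylbenzaldehyde
Conditions: MgCl2, Et3N, (CH2O)n, MeCN, reflux; aq. HCl
Reagents that add atoms: paraformaldehyde (formaldehyde), C=O
Why: Magnesium-mediated ortho-formylation (Casnati–Skattebøl) delivers the formyl group only ortho to the phenoxide, and C6 is the single free ortho position of creosol.

Step 7
Reactants: 9 2-hydroxy-3-methoxy-5-methylbenzaldehyde
Product: 10 2,3-dihydroxy-5-methylbenzaldehyde
Conditions: BBr3, CH2Cl2, −78 → 0 °C; H2O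
Reagents that add atoms: none
Why: Lewis-acid cleavage of the aryl methyl ether with BBr3 is the standard conversion of an o-vanillin into the catechol aldehyde, and it frees the oxygen that has to be the ring B phenol of the target.

Step 8
Reactants: 10 2,3-dihydroxy-5-methylbenzaldehyde
Product: 11 2-hydroxy-3-(methoxymethoxy)-5-methylbenzaldehyde
Conditions: NaH (2.1 equiv), DMF, 0 → 25 °C; MeOCH2Cl (1.0 equiv)
Reagents that add atoms: chloromethyl methyl ether, COCCl
Why: Williamson alkylation of the dianion should occur at the 3-phenoxide, which is neither conjugated with nor chelated to the formyl group and is therefore the more nucleophilic oxygen, leaving the 2-OH free.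

Step 9
Reactants: 11 2-hydroxy-3-(methoxymethoxy)-5-methylbenzaldehyde; 12 trichloroethylene
Product: 14 2-{[(E)-1,2-dichloroethenyl]oxy}-3-(methoxymethoxy)-5-methylbenzaldehyde, via dichloroacetylene 13 (not isolated)
Conditions: K2CO3, DMF, 70 °C
Reagents that add atoms: none
Why: Base removes HCl from trichloroethylene and the phenoxide adds anti across the dichloroacetylene formed, the established route to aryl (E)-1,2-dichlorovinyl ethers, which tolerates the aldehyde and the flanked phenol because the electrophile is linear.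

Step 10
Reactants: 14 2-{[(E)-1,2-dichloroethenyl]oxy}-3-(methoxymethoxy)-5-methylbenzaldehyde
Product: 15 2-{2-{[(E)-1,2-dichloroethenyl]oxy}-3-(methoxymethoxy)-5-methylphenyl}-1,3-dioxolane
Conditions: Me3SiOCH2CH2OSiMe3, Me3SiOSO2CF3 (cat.), CH2Cl2, −78 → −20 °C; pyridine
Reagents that add atoms: 1,2-bis(trimethylsilyloxy)ethane, C[Si](C)(C)OCCO[Si](C)(C)C
Why: Noyori acetalisation runs aprotically at low temperature, so the MOM ether and the dichlorovinyl ether should survive while the aldehyde is masked against n-BuLi.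

Step 11
Reactants: 15 2-{2-{[(E)-1,2-dichloroethenyl]oxy}-3-(methoxymethoxy)-5-methylphenyl}-1,3-dioxolane
Product: 18 triethyl({3-[2-(1,3-dioxolan-2-yl)-6-(methoxymethoxy)-4-methylphenoxy]prop-2-yn-1-yl}oxy)silane, via lithium aryloxyacetylide 16 (not isolated), via lithium propargyl alkoxide 17 (not isolated)
Conditions: n-BuLi (2.2 equiv), THF, −78 → −40 °C; (CH2O)n (1.5 equiv), −40 → 0 °C; Et3SiCl, 0 → 25 °C
Reagents that add atoms: paraformaldehyde (formaldehyde), C=O; chlorotriethylsilane, CC[Si](CC)(CC)Cl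
Why: Dehydrochlorination of the dichlorovinyl ether and chlorine–lithium exchange (Greene-type alkynyl ether synthesis) give the lithium acetylide, which adds to formaldehyde, and silylation of the alkoxide in the flask avoids handling the acid-sensitive 3-aryloxypropargyl alcohol.

Step 12
Reactants: 7 (S,E)-5-[(tert-butyldimethylsilyl)oxy]-1-diazo-7-methyloct-3-en-2-one; 18 triethyl({3-[2-(1,3-dioxolan-2-yl)-6-(methoxymethoxy)-4-methylphenoxy]prop-2-yn-1-yl}oxy)silane
Product: 23 3-[2-(1,3-dioxolan-2-yl)-6-(methoxymethoxy)-4-methylphenoxy]-6-{(S)-1-[(tert-butyldimethylsilyl)oxy]-3-methylbutyl}-2-{[(triethylsilyl)oxy]methyl}phenol (ring A phenol), via vinylketene 19 (not isolated), via vinylcyclobutenone 20 (not isolated), via dienylketene 21 (not isolated), via cyclohexadienone 22 (not isolated)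
Conditions: hν (Hg lamp, Pyrex filter, λ > 290 nm), ClCH2CH2Cl, 25 °C; then 80 °C
Reagents that add atoms: none
Why: Danheiser benzannulation in its photochemical Wolff form (closest known type: vinylketene plus alkoxy- or siloxyalkyne): light expels N2 from 7 and the alkenyl group migrates to the carbene carbon (bond C4–C5) to give vinylketene 19. The alkynyl ether 18 adds [2+2] across the ketene C=C, its CH2O-bearing carbon bonding to the ketene carbonyl carbon (C1–C2) and its aryloxy carbon to the ketene α-carbon (C5–C6), to give 20. Thermal 4π electrocyclic opening of 20 gives dienylketene 21, and ring A, the only ring formed, closes by a 6π electrocyclisation between the ketene carbon and the alkene terminus (C2–C3), after which 22 tautomerises to the phenol. No stereocentre is created, and the silyloxy carbon lies outside the reacting π system and should keep its (S) configuration. The one selectivity needed is regiochemical (aryloxy at C6 para to the side chain, the CH2OSiEt3 carbon between the two oxygens), and it is secured by the polarisation of the alkynyl ether, which is nucleophilic at the carbon remote from oxygen and meets the electrophilic ketene carbonyl carbon. Filtered light and a slight excess of 7 are chosen so that the diazoketone and not the aryl ether absorbs and ketene dimerisation does not starve the alkyne.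

Step 13
Reactants: 23 ring A phenol
Product: 24 1-{(S)-1-[(tert-butyldimethylsilyl)oxy]-3-methylbutyl}-4-[2-(1,3-dioxolan-2-yl)-6-(methoxymethoxy)-4-methylphenoxy]-2-methoxy-3-{[(triethylsilyl)oxy]methyl}benzene
Conditions: MeI, K2CO3, DMF, 25 °C
Reagents that add atoms: iodomethane, CI
Why: Williamson methylation should occur only at the phenol, the sole oxygen acidic enough for carbonate, and silyl transfer from an alkyl oxygen to the phenoxide is thermodynamically uphill.

Step 14
Reactants: 24 the C2 methyl ether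
Product: 25 3-{(S)-1-[(tert-butyldimethylsilyl)oxy]-3-methylbutyl}-6-[2-(1,3-dioxolan-2-yl)-6-(methoxymethoxy)-4-methylphenoxy]-2-methoxybenzaldehyde
Conditions: (COCl)2, DMSO, CH2Cl2, −78 → −30 °C; Et3N, −78 → 0 °C
Reagents that add atoms: none
Why: Swern oxidation applied directly to a primary triethylsilyl ether, in which the chlorosulfonium salt cleaves the Et3Si–O bond to the alkoxysulfonium ion that collapses to the aldehyde with Et3N, while the secondary t-BuMe2Si ether, the dioxolane and the MOM ether should not react.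

Step 15
Reactants: 25 the ring A aldehyde
Product: 26 6-[2-(1,3-dioxolan-2-yl)-6-(methoxymethoxy)-4-methylphenoxy]-3-[(S)-1-hydroxy-3-methylbutyl]-2-methoxybenzaldehyde
Conditions: Bu4NF, THF, 0 → 25 °C; H2O
Reagents that add atoms: none
Why: Fluoride-induced desilylation breaks only the Si–O bond, so the (S) carbinol should be set free without epimerisation, and the non-enolisable aldehyde and both acetal-type groups tolerate fluoride.

Step 16
Reactants: 26 the hydroxy aldehyde
Product: 27 (S)-1-{4-[2-(1,3-dioxolan-2-yl)-6-(methoxymethoxy)-4-methylphenoxy]-3-formyl-2-methoxyphenyl}-3-methylbutyl acetate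
Conditions: Ac2O, pyridine, 4-(dimethylamino)pyridine (cat.), CH2Cl2, 25 °C
Reagents that add atoms: acetic anhydride, CC(=O)OC(C)=O
Why: Nucleophile-catalysed O-acylation of the only free hydroxyl takes place at oxygen, so the configuration at carbon is retained.

Step 17
Reactants: 27 the acetoxy aldehyde
Product: 28 3-[(S)-1-acetoxy-3-methylbutyl]-6-[2-(1,3-dioxolan-2-yl)-6-(methoxymethoxy)-4-methylphenoxy]-2-methoxybenzoic acid
Conditions: NaClO2, NaH2PO4, 2-methylbut-2-ene, t-BuOH/THF/H2O, 0 → 25 °C
Reagents that add atoms: sodium chlorite, [Na+].[O-]Cl=O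
Why: Pinnick oxidation converts even flanked aryl aldehydes into acids, the alkene scavenger removes HOCl, and the brief exposure to phosphate buffer should leave the dioxolane, the MOM ether and the acetate intact.

Step 18
Reactants: 28 the acetoxy acid
Product: 29 3-[(S)-1-acetoxy-3-methylbutyl]-6-(2-formyl-6-hydroxy-4-methylphenoxy)-2-methoxybenzoic acid
Conditions: CF3CO2H, H2O, CH2Cl2, 0 → 25 °C
Reagents that add atoms: water, O
Why: Acid-catalysed acetal hydrolysis and MOM ether cleavage both proceed through oxocarbenium ions in one operation, and trifluoroacetic acid with little water is chosen because it should neither hydrolyse the secondary acetate nor ionise a benzylic C–O bond on the carboxyl-bearing ring at this temperature.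

Step 19
Reactants: 29 the phenol aldehyde
Product: 30 3-[(S)-1-acetoxy-3-methylbutyl]-6-{2-hydroxy-4-methyl-6-[(E)-3-oxobut-1-en-1-yl]phenoxy}-2-methoxybenzoic acid (CNP0281268.1)
Conditions: Ph3P=CHC(O)CH3 (3 equiv), THF, 60 °C; aq. KHSO4
Reagents that add atoms: 1-(triphenylphosphoranylidene)propan-2-one, CC(=O)C=P(c1ccccc1)(c1ccccc1)c1ccccc1
Why: Wittig olefination with the ketone-stabilised ylide should give the (E)-enone, the excess covers the equivalent protonated by the carboxylic acid, and the phenol and the acetate are tolerated under these neutral conditions.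

Compound list

1 | (S)-2-hydroxy-4-methylpentanoic acid (L-leucic acid) | CC(C)C[C@H](O)C(=O)O | starting material
2 | methyl (S)-2-hydroxy-4-methylpentanoate | COC(=O)[C@H](CC(C)C)O | intermediate
3 | methyl (S)-2-[(tert-butyldimethylsilyl)oxy]-4-methylpentanoate | COC(=O)[C@H](CC(C)C)O[Si](C)(C)C(C)(C)C | intermediate
4 | (S)-2-[(tert-butyldimethylsilyl)oxy]-4-methylpentanal | O=C[C@H](CC(C)C)O[Si](C)(C)C(C)(C)C | intermediate
5 | (S,E)-5-[(tert-butyldimethylsilyl)oxy]-7-methyloct-3-en-2-one | CC(=O)/C=C/[C@H](CC(C)C)O[Si](C)(C)C(C)(C)C | intermediate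
6 | (S,E)-7-[(tert-butyldimethylsilyl)oxy]-1,1,1-trifluoro-9-methyldec-5-ene-2,4-dione (trifluoroacetyl diketone) | O=C(CC(=O)/C=C/[C@H](CC(C)C)O[Si](C)(C)C(C)(C)C)C(F)(F)F | intermediate (not isolated)
7 | (S,E)-5-[(tert-butyldimethylsilyl)oxy]-1-diazo-7-methyloct-3-en-2-one | [N-]=[N+]=CC(=O)/C=C/[C@H](CC(C)C)O[Si](C)(C)C(C)(C)C | intermediate
8 | 2-methoxy-4-methylphenol (creosol) | COc1cc(C)ccc1O | starting material
9 | 2-hydroxy-3-methoxy-5-methylbenzaldehyde | COc1cc(C)cc(C=O)c1O | intermediate
10 | 2,3-dihydroxy-5-methylbenzaldehyde | Oc1cc(C)cc(C=O)c1O | intermediate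
11 | 2-hydroxy-3-(methoxymethoxy)-5-methylbenzaldehyde | COCOc1cc(C)cc(C=O)c1O | intermediate
12 | trichloroethylene | ClC=C(Cl)Cl | starting material
13 | dichloroacetylene | ClC#CCl | intermediate (not isolated)
14 | 2-{[(E)-1,2-dichloroethenyl]oxy}-3-(methoxymethoxy)-5-methylbenzaldehyde | COCOc1cc(C)cc(C=O)c1O/C(Cl)=C\Cl | intermediate
15 | 2-{2-{[(E)-1,2-dichloroethenyl]oxy}-3-(methoxymethoxy)-5-methylphenyl}-1,3-dioxolane | COCOc1cc(C)cc(C2OCCO2)c1O/C(Cl)=C\Cl | intermediate
16 | lithium 2-[2-(1,3-dioxolan-2-yl)-6-(methoxymethoxy)-4-methylphenoxy]ethyn-1-ide (lithium aryloxyacetylide) | [Li]C#COc1c(OCOC)cc(C)cc1C1OCCO1 | intermediate (not isolated)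
17 | lithium 3-[2-(1,3-dioxolan-2-yl)-6-(methoxymethoxy)-4-methylphenoxy]prop-2-yn-1-olate (lithium propargyl alkoxide) | [Li]OCC#COc1c(OCOC)cc(C)cc1C1OCCO1 | intermediate (not isolated)
18 | triethyl({3-[2-(1,3-dioxolan-2-yl)-6-(methoxymethoxy)-4-methylphenoxy]prop-2-yn-1-yl}oxy)silane | CC[Si](CC)(CC)OCC#COc1c(OCOC)cc(C)cc1C1OCCO1 | intermediate
19 | (3E,5S)-5-[(tert-butyldimethylsilyl)oxy]-7-methylocta-1,3-dien-1-one (vinylketene) | O=C=C/C=C/[C@H](CC(C)C)O[Si](C)(C)C(C)(C)C | intermediate (not isolated)
20 | 3-[2-(1,3-dioxolan-2-yl)-6-(methoxymethoxy)-4-methylphenoxy]-4-{(1E,3S)-3-[(tert-butyldimethylsilyl)oxy]-5-methylhex-1-en-1-yl}-2-{[(triethylsilyl)oxy]methyl}cyclobut-2-en-1-one (both C4 epimers) | O=C1C(CO[Si](CC)(CC)CC)=C(Oc2c(OCOC)cc(C)cc2C2OCCO2)C1/C=C/[C@H](CC(C)C)O[Si](C)(C)C(C)(C)C | intermediate (not isolated)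
21 | (3E,5E,7S)-3-[2-(1,3-dioxolan-2-yl)-6-(methoxymethoxy)-4-methylphenoxy]-7-[(tert-butyldimethylsilyl)oxy]-9-methyl-2-{[(triethylsilyl)oxy]methyl}deca-1,3,5-trien-1-one (dienylketene; ketene and alkenyl groups cis on C3=C4) | O=C=C(CO[Si](CC)(CC)CC)/C(Oc1c(OCOC)cc(C)cc1C1OCCO1)=C\C=C\[C@H](CC(C)C)O[Si](C)(C)C(C)(C)C | intermediate (not isolated)
22 | 3-[2-(1,3-dioxolan-2-yl)-6-(methoxymethoxy)-4-methylphenoxy]-6-{(S)-1-[(tert-butyldimethylsilyl)oxy]-3-methylbutyl}-2-{[(triethylsilyl)oxy]methyl}cyclohexa-2,4-dien-1-one (both C6 epimers) | O=C1C(CO[Si](CC)(CC)CC)=C(Oc2c(OCOC)cc(C)cc2C2OCCO2)C=CC1[C@H](CC(C)C)O[Si](C)(C)C(C)(C)C | intermediate (not isolated)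
23 | 3-[2-(1,3-dioxolan-2-yl)-6-(methoxymethoxy)-4-methylphenoxy]-6-{(S)-1-[(tert-butyldimethylsilyl)oxy]-3-methylbutyl}-2-{[(triethylsilyl)oxy]methyl}phenol | Oc1c([C@H](CC(C)C)O[Si](C)(C)C(C)(C)C)ccc(Oc2c(OCOC)cc(C)cc2C2OCCO2)c1CO[Si](CC)(CC)CC | intermediate
24 | 1-{(S)-1-[(tert-butyldimethylsilyl)oxy]-3-methylbutyl}-4-[2-(1,3-dioxolan-2-yl)-6-(methoxymethoxy)-4-methylphenoxy]-2-methoxy-3-{[(triethylsilyl)oxy]methyl}benzene | COc1c([C@H](CC(C)C)O[Si](C)(C)C(C)(C)C)ccc(Oc2c(OCOC)cc(C)cc2C2OCCO2)c1CO[Si](CC)(CC)CC | intermediate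
25 | 3-{(S)-1-[(tert-butyldimethylsilyl)oxy]-3-methylbutyl}-6-[2-(1,3-dioxolan-2-yl)-6-(methoxymethoxy)-4-methylphenoxy]-2-methoxybenzaldehyde | COc1c([C@H](CC(C)C)O[Si](C)(C)C(C)(C)C)ccc(Oc2c(OCOC)cc(C)cc2C2OCCO2)c1C=O | intermediate
26 | 6-[2-(1,3-dioxolan-2-yl)-6-(methoxymethoxy)-4-methylphenoxy]-3-[(S)-1-hydroxy-3-methylbutyl]-2-methoxybenzaldehyde | COc1c([C@H](CC(C)C)O)ccc(Oc2c(OCOC)cc(C)cc2C2OCCO2)c1C=O | intermediate
27 | (S)-1-{4-[2-(1,3-dioxolan-2-yl)-6-(methoxymethoxy)-4-methylphenoxy]-3-formyl-2-methoxyphenyl}-3-methylbutyl acetate | COc1c([C@H](CC(C)C)OC(C)=O)ccc(Oc2c(OCOC)cc(C)cc2C2OCCO2)c1C=O | intermediate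
28 | 3-[(S)-1-acetoxy-3-methylbutyl]-6-[2-(1,3-dioxolan-2-yl)-6-(methoxymethoxy)-4-methylphenoxy]-2-methoxybenzoic acid | COc1c([C@H](CC(C)C)OC(C)=O)ccc(Oc2c(OCOC)cc(C)cc2C2OCCO2)c1C(=O)O | intermediate
29 | 3-[(S)-1-acetoxy-3-methylbutyl]-6-(2-formyl-6-hydroxy-4-methylphenoxy)-2-methoxybenzoic acid | COc1c([C@H](CC(C)C)OC(C)=O)ccc(Oc2c(O)cc(C)cc2C=O)c1C(=O)O | intermediate
30 | 3-[(S)-1-acetoxy-3-methylbutyl]-6-{2-hydroxy-4-methyl-6-[(E)-3-oxobut-1-en-1-yl]phenoxy}-2-methoxybenzoic acid (CNP0281268.1) | COc1c([C@H](CC(C)C)OC(C)=O)ccc(Oc2c(O)cc(C)cc2/C=C/C(C)=O)c1C(=O)O | target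

Total step count: 19 (5 for the diazoketone, 6 for the alkynyl ether, the benzannulation, 7 after it).
Longest linear sequence: 14 steps (8 to 30, steps 6–11 and 12–19).

Steps most likely to fail

First, step 12 (key step). The photogenerated ketene may be captured too slowly by the aryloxyalkyne, so that ketene dimerisation or photochemical degradation of the alkynyl ether and of the product under long irradiation takes over. The fallback reaches the same vinylketene in the dark. It sets out from 7: a Wolff rearrangement catalysed by silver benzoate (AgO2CPh) with Et3N in aqueous THF should trap the ketene with water (Arndt–Eistert homologation) as (S,E)-5-[(tert-butyldimethylsilyl)oxy]-7-methyloct-3-enoic acid F1. 1-Chloro-N,N,2-trimethylprop-1-en-1-amine in CH2Cl2 should convert this under neutral conditions into (S,E)-5-[(tert-butyldimethylsilyl)oxy]-7-methyloct-3-enoyl chloride F2. Slow addition of F2 to 18 and Et3N in ClCH2CH2Cl at 80 °C should then generate 19 by dehydrochlorination at low stationary concentration; the sequence runs on through 20, 21 and 22 and comes back to the route at 23.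

Second, step 11. The lithium acetylide may decompose while it is warmed with polymeric formaldehyde, excess formaldehyde may over-add to give silylated hemiformals, or ring lithiation next to the MOM group may compete. The fallback replaces hydroxymethylation by acylation and reduction. It sets out from 15: 16 is generated as before but captured at −78 °C with ethyl chloroformate to give ethyl 3-[2-(1,3-dioxolan-2-yl)-6-(methoxymethoxy)-4-methylphenoxy]prop-2-ynoate F3. i-Bu2AlH in CH2Cl2 at −78 °C should reduce the ester to 3-[2-(1,3-dioxolan-2-yl)-6-(methoxymethoxy)-4-methylphenoxy]prop-2-yn-1-ol F4, which is silylated at once (Et3SiCl, imidazole, CH2Cl2) and comes back to the route at 18.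

Third, step 18. While the MOM ether is being cleaved, the acetate may be lost by acid-catalysed hydrolysis or by ionisation of the benzylic C–O bond, with racemisation or elimination. The fallback unmasks ring B before any ester is present. It sets out from 26: Pinnick oxidation should give 6-[2-(1,3-dioxolan-2-yl)-6-(methoxymethoxy)-4-methylphenoxy]-3-[(S)-1-hydroxy-3-methylbutyl]-2-methoxybenzoic acid F5. Aqueous HCl in THF then removes dioxolane and MOM to give 6-(2-formyl-6-hydroxy-4-methylphenoxy)-3-[(S)-1-hydroxy-3-methylbutyl]-2-methoxybenzoic acid F6. Wittig olefination with Ph3P=CHC(O)CH3 should give 3-[(S)-1-hydroxy-3-methylbutyl]-6-{2-hydroxy-4-methyl-6-[(E)-3-oxobut-1-en-1-yl]phenoxy}-2-methoxybenzoic acid F7. Ac2O, pyridine and 4-(dimethylamino)pyridine acetylate both hydroxyls (the mixed anhydride of the acid is hydrolysed on aqueous work-up) to give 6-{2-acetoxy-4-methyl-6-[(E)-3-oxobut-1-en-1-yl]phenoxy}-3-[(S)-1-acetoxy-3-methylbutyl]-2-methoxybenzoic acid F8. NH4OAc in aqueous methanol should then cleave the aryl acetate alone, and the sequence comes back to the route at 30.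

Further compounds

F1 | step 12 | (S,E)-5-[(tert-butyldimethylsilyl)oxy]-7-methyloct-3-enoic acid | OC(=O)C/C=C/[C@H](CC(C)C)O[Si](C)(C)C(C)(C)C
F2 | step 12 | (S,E)-5-[(tert-butyldimethylsilyl)oxy]-7-methyloct-3-enoyl chloride | ClC(=O)C/C=C/[C@H](CC(C)C)O[Si](C)(C)C(C)(C)C
F3 | step 11 | ethyl 3-[2-(1,3-dioxolan-2-yl)-6-(methoxymethoxy)-4-methylphenoxy]prop-2-ynoate | CCOC(=O)C#COc1c(OCOC)cc(C)cc1C1OCCO1
F4 | step 11 | 3-[2-(1,3-dioxolan-2-yl)-6-(methoxymethoxy)-4-methylphenoxy]prop-2-yn-1-ol | OCC#COc1c(OCOC)cc(C)cc1C1OCCO1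
F5 | step 18 | 6-[2-(1,3-dioxolan-2-yl)-6-(methoxymethoxy)-4-methylphenoxy]-3-[(S)-1-hydroxy-3-methylbutyl]-2-methoxybenzoic acid | COc1c([C@H](CC(C)C)O)ccc(Oc2c(OCOC)cc(C)cc2C2OCCO2)c1C(=O)O
F6 | step 18 | 6-(2-formyl-6-hydroxy-4-methylphenoxy)-3-[(S)-1-hydroxy-3-methylbutyl]-2-methoxybenzoic acid | COc1c([C@H](CC(C)C)O)ccc(Oc2c(O)cc(C)cc2C=O)c1C(=O)O
F7 | step 18 | 3-[(S)-1-hydroxy-3-methylbutyl]-6-{2-hydroxy-4-methyl-6-[(E)-3-oxobut-1-en-1-yl]phenoxy}-2-methoxybenzoic acid | COc1c([C@H](CC(C)C)O)ccc(Oc2c(O)cc(C)cc2/C=C/C(C)=O)c1C(=O)O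
F8 | step 18 | 6-{2-acetoxy-4-methyl-6-[(E)-3-oxobut-1-en-1-yl]phenoxy}-3-[(S)-1-acetoxy-3-methylbutyl]-2-methoxybenzoic acid | COc1c([C@H](CC(C)C)OC(C)=O)ccc(Oc2c(OC(C)=O)cc(C)cc2/C=C/C(C)=O)c1C(=O)O
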